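**Retrosynthetic overview**

1. Numbering used throughout: 1,4,4a,5,8,8a-hexahydronaphthalene core. Ring A = C1–C4, C4a, C8a (esters on C1 and C4, hexadecyl on C2). Ring B = C4a, C5–C8, C8a (ketone C5, ester C6, hexadecyl on C7).
2. Enabling feature: the C5 ketone carbon of ring B is γ to the carboxyl carbon on C4 of ring A (C4–C4a–C5). C5 can therefore be carried at the carbinol level as a γ-lactone of that carboxyl, i.e. as the oxygen-bearing terminus of a dienyl ester. Target ⇐ oxidation and lactone opening of a tricyclic lactone.
3. Key disconnection: ring B and the lactone ⇐ intramolecular Diels–Alder reaction of a 1-acyloxy-2-(methoxycarbonyl)-3-hexadecylbuta-1,3-diene across the C4a=C8a alkene of a 1,4-dihydroterephthalic half ester (bonds C8–C8a and C4a–C5).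
4. Fragments: the diene unit ⇐ diketene + hexadecylmagnesium bromide, then formylation. The ring A acid ⇐ Birch reduction of dimethyl 2-hexadecylterephthalate (from dimethyl 2-bromoterephthalate and 1-hexadecene), with a lipase resolution fixing C4; C1 is set later by equilibration.
5. Ring order: ring A first (from the arene); ring B and the temporary lactone together in the key step; the lactone is opened at the end.

Key step: step 7

Assumption: Candida rugosa lipase is taken to hydrolyse, among the stereoisomers of the racemic dihydroterephthalate diester, the unhindered ester whose α-carbon is (S); with the opposite preference the unreacted diester would be used after chemical monohydrolysis.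

**Route**

Step 1
Reactants: 1 dimethyl 2-bromoterephthalate; 2 1-hexadecene
Product: 4 dimethyl 2-hexadecylterephthalate, via 9-hexadecyl-9-borabicyclo[3.3.1]nonane 3 (not isolated)
Conditions: 2, 9-BBN, THF, 0 °C to rt; then 1, Pd(dppf)Cl2 (3 mol %), K3PO4, THF–DMF–H2O, 65 °C
Reagents that add atoms: none
Why: B-alkyl Suzuki–Miyaura coupling: anti-Markovnikov hydroboration gives the primary alkylborane, which after base activation transmetalates to the arylpalladium bromide formed from the electron-poor bromide at zerovalent palladium, and no stereocenter is created.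

Step 2
Reactants: 4 dimethyl 2-hexadecylterephthalate
Product: 5 dimethyl 2-hexadecylcyclohexa-2,5-diene-1,4-dicarboxylate (racemic; cis and trans)
Conditions: Li, NH3(l)–THF, t-BuOH, −78 °C; then NH4Cl
Reagents that add atoms: none
Why: Birch reduction: the electron-poor terephthalate takes up two electrons and is protonated kinetically at the two ester-bearing carbons (the α-carbons of the ester dienolates), which should give the skipped 2,5-diene; the two new stereocenters form without control and 5 is carried on as the racemic cis/trans mixture.

Step 3
Reactants: 5 dimethyl 2-hexadecylcyclohexa-2,5-diene-1,4-dicarboxylate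
Product: 6 (1S)-3-hexadecyl-4-(methoxycarbonyl)cyclohexa-2,5-diene-1-carboxylic acid (both C4 epimers)
Conditions: Candida rugosa lipase, pH 7.2 phosphate buffer–i-Pr2O, 30 °C, stopped before half conversion (pH-stat); acid separated from unreacted diester by extraction
Reagents that add atoms: water, O
Why: Lipase-catalysed enantioselective ester hydrolysis (kinetic resolution of an α-stereogenic ester): only the ester remote from the hexadecyl chain should fit the active site and the enzyme should select the (S) configuration at its α-carbon, which becomes C4 of the target and is the only stereocenter that has to be set here, because the resulting carboxylate is not α-acidic and the ester-bearing carbon (future C1) is corrected in step 8.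

Step 4
Reactants: 7 1-bromohexadecane; 8 diketene
Product: 10 3-methylidenenonadecanoic acid, via hexadecylmagnesium bromide 9 (not isolated)
Conditions: 7, Mg, THF, reflux; then 8, NiCl2 (5 mol %), THF, −30 to 0 °C; aqueous HCl
Reagents that add atoms: none
Why: Nickel-catalysed coupling of the Grignard reagent at the vinylic C–O bond of diketene (ring-opening cross-coupling of the enol lactone) should give the 3-methylidene acid with the 1,1-disubstituted alkene in place; no stereocenter.

Step 5
Reactants: 10 3-methylidenenonadecanoic acid
Product: 11 methyl 3-methylidenenonadecanoate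
Conditions: MeI, KHCO3, DMF, rt
Reagents that add atoms: iodomethane, CI
Why: SN2 O-methylation of the carboxylate under weakly basic conditions, chosen so that the β,γ-double bond does not move into conjugation; no stereocenter.

Step 6
Reactants: 11 methyl 3-methylidenenonadecanoate; 6 (1S)-3-hexadecyl-4-(methoxycarbonyl)cyclohexa-2,5-diene-1-carboxylic acid
Product: 14 (1Z)-2-(methoxycarbonyl)-3-methylidenenonadec-1-en-1-yl (1S)-3-hexadecyl-4-(methoxycarbonyl)cyclohexa-2,5-diene-1-carboxylate, via sodium formyl-enolate 12 (not isolated), via acid chloride 13 (not isolated)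
Conditions: 11, NaH, HCO2Me, THF, 0 °C to rt, then volatiles removed; separately 6, 1-chloro-N,N,2-trimethylprop-1-en-1-amine, CH2Cl2, 0 °C; the acid chloride solution added to the enolate in THF, −78 to 0 °C
Reagents that add atoms: methyl formate, COC=O
Why: Claisen formylation at the α-carbon of the ester dienolate gives a chelated sodium formyl-enolate that should be O-acylated by the acid chloride (made under neutral conditions by the Ghosez method so that the doubly allylic α-stereocenter is not enolised), which places the acyloxy group cis to the ester and leaves the (1S) centre untouched.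

Step 7
Reactants: 14 (1Z)-2-(methoxycarbonyl)-3-methylidenenonadec-1-en-1-yl (1S)-3-hexadecyl-4-(methoxycarbonyl)cyclohexa-2,5-diene-1-carboxylate
Product: 15 dimethyl (4R,4aS,8aR)-4-carboxy-2,7-dihexadecyl-5-hydroxy-1,4,4a,5,8,8a-hexahydronaphthalene-1,6-dicarboxylate 4,5-lactone (C1 and C5 epimers)
Conditions: toluene (0.005 M), BHT (cat.), degassed, sealed tube, 170 °C
Reagents that add atoms: none
Why: On heating, the 1-acyloxy-2-(methoxycarbonyl)diene and the cis-disubstituted C4a=C8a alkene of the cyclohexa-2,5-diene should unite in a concerted, suprafacial intramolecular [4+2] cycloaddition (diene LUMO lowered by its ester, alkene HOMO of a dialkyl-substituted olefin) that forms C8–C8a and C4a–C5 in one operation. The closest known reaction type is the type 1 intramolecular Diels–Alder reaction of ester-tethered 1,3,8-nonatrienes, which gives lactone-fused cyclohexenes. Ring B closes as the six-membered cycloaddition ring through C8–C8a and C4a–C5, and the γ-lactone closes as the five-membered tether ring (O–C(=O)–C4 bridging C5 and C4a) in the same event. C4a and C8a are controlled by the existing C4 stereocenter: the three-atom tether can reach only the alkene face that carries the C4 carboxyl, and suprafacial addition then puts H-4, H-4a and H-8a on one face (cis ring fusion), whereas C5 is formed without control and is erased by oxidation in step 10. The step needs site selectivity (C4a=C8a against C2=C3, secured because addition to C2=C3 would have to build a quaternary carbon at the hexadecyl-bearing C2), regioselectivity (fixed by the tether length, a bridged mode being out of reach) and a diene with the acyloxy group outside (the push-pull enol ester double bond equilibrates thermally).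

Step 8
Reactants: 15 tricyclic lactone (C1 and C5 epimers)
Product: 16 dimethyl (1S,4R,4aS,8aR)-4-carboxy-2,7-dihexadecyl-5-hydroxy-1,4,4a,5,8,8a-hexahydronaphthalene-1,6-dicarboxylate 4,5-lactone (C5 epimers)
Conditions: DBU (0.3 equiv), toluene, 50 °C
Reagents that add atoms: none
Why: Base-mediated epimerisation through the ester dienolate with α-reprotonation (thermodynamic control): C1–H is allylic and α to an ester, the lactone α-carbon C4 can only return to the cis-fused lactone, and the C1 ester should settle on the convex face, trans to C8, which is the configuration of the target.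

Step 9
Reactants: 16 tricyclic lactone with C1 corrected
Product: 18 trimethyl (1S,4R,4aS,8aR)-2,7-dihexadecyl-5-hydroxy-1,4,4a,5,8,8a-hexahydronaphthalene-1,4,6-tricarboxylate (C5 epimers; used crude), via lithium carboxylate 17 (not isolated)
Conditions: LiOH·H2O (1.05 equiv), THF–H2O, 0 °C; solvent removed; then MeI, DMF, 0 °C to rt
Reagents that add atoms: lithium hydroxide, [Li+].[OH-]; iodomethane, CI
Why: Saponification of the γ-lactone (acyl–oxygen cleavage, faster than attack on the two hindered methyl esters) followed by SN2 methylation of the carboxylate without acidification should unmask the C5 carbinol and the C4 methyl ester, while C4 is never an enolisable ester under base and relactonisation is avoided.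

Step 10
Reactants: 18 hydroxy triester (C5 epimers)
Product: 19 trimethyl (1S,4R,4aS,8aR)-2,7-dihexadecyl-5-oxo-1,4,4a,5,8,8a-hexahydronaphthalene-1,4,6-tricarboxylate (CNP0149813.1)
Conditions: Dess–Martin periodinane, NaHCO3, CH2Cl2, 0 °C to rt
Reagents that add atoms: none
Why: Dess–Martin oxidation of the secondary allylic alcohol (both C5 epimers converge) under buffered, non-basic conditions should give the enone without touching the now enolisable C4a–H, so that the cis ring fusion set in step 7 is kept.

**Compound list**

1 | dimethyl 2-bromoterephthalate | COC(=O)c1ccc(C(=O)OC)c(Br)c1 | starting material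
2 | 1-hexadecene | CCCCCCCCCCCCCCC=C | starting material
3 | 9-hexadecyl-9-borabicyclo[3.3.1]nonane | CCCCCCCCCCCCCCCCB1C2CCCC1CCC2 | intermediate
4 | dimethyl 2-hexadecylterephthalate | CCCCCCCCCCCCCCCCc1cc(C(=O)OC)ccc1C(=O)OC | intermediate
5 | dimethyl 2-hexadecylcyclohexa-2,5-diene-1,4-dicarboxylate (racemic, cis and trans) | CCCCCCCCCCCCCCCCC1=CC(C(=O)OC)C=CC1C(=O)OC | intermediate
6 | (1S)-3-hexadecyl-4-(methoxycarbonyl)cyclohexa-2,5-diene-1-carboxylic acid (C4 epimers) | CCCCCCCCCCCCCCCCC1=C[C@@H](C(=O)O)C=CC1C(=O)OC | intermediate
7 | 1-bromohexadecane | CCCCCCCCCCCCCCCCBr | starting material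
8 | diketene (4-methylideneoxetan-2-one) | C=C1CC(=O)O1 | starting material
9 | hexadecylmagnesium bromide | CCCCCCCCCCCCCCCC[Mg]Br | intermediate
10 | 3-methylidenenonadecanoic acid | CCCCCCCCCCCCCCCCC(=C)CC(=O)O | intermediate
11 | methyl 3-methylidenenonadecanoate | CCCCCCCCCCCCCCCCC(=C)CC(=O)OC | intermediate
12 | sodium (1Z)-2-(methoxycarbonyl)-3-methylidenenonadec-1-en-1-olate | CCCCCCCCCCCCCCCCC(=C)/C(C(=O)OC)=C/[O-].[Na+] | intermediate
13 | (1S)-3-hexadecyl-4-(methoxycarbonyl)cyclohexa-2,5-diene-1-carbonyl chloride (C4 epimers) | CCCCCCCCCCCCCCCCC1=C[C@@H](C(=O)Cl)C=CC1C(=O)OC | intermediate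
14 | (1Z)-2-(methoxycarbonyl)-3-methylidenenonadec-1-en-1-yl (1S)-3-hexadecyl-4-(methoxycarbonyl)cyclohexa-2,5-diene-1-carboxylate (C4 epimers of the ring) | CCCCCCCCCCCCCCCCC1=C[C@@H](C(=O)O/C=C(\C(=O)OC)C(=C)CCCCCCCCCCCCCCCC)C=CC1C(=O)OC | intermediate
15 | tricyclic lactone: dimethyl (4R,4aS,8aR)-4-carboxy-2,7-dihexadecyl-5-hydroxy-1,4,4a,5,8,8a-hexahydronaphthalene-1,6-dicarboxylate 4,5-lactone; H-4, H-4a, H-8a cis; C1 and C5 epimers | CCCCCCCCCCCCCCCCC1=C[C@@H](C(=O)O3)[C@H]2C3C(C(=O)OC)=C(CCCCCCCCCCCCCCCC)C[C@H]2C1C(=O)OC | intermediate
16 | tricyclic lactone with (1S) ester, trans to C8: dimethyl (1S,4R,4aS,8aR)-4-carboxy-2,7-dihexadecyl-5-hydroxy-1,4,4a,5,8,8a-hexahydronaphthalene-1,6-dicarboxylate 4,5-lactone; C5 epimers | CCCCCCCCCCCCCCCCC1=C[C@@H](C(=O)O3)[C@H]2C3C(C(=O)OC)=C(CCCCCCCCCCCCCCCC)C[C@H]2[C@@H]1C(=O)OC | intermediate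
17 | lithium (1S,4R,4aS,8aR)-2,7-dihexadecyl-5-hydroxy-1,6-bis(methoxycarbonyl)-1,4,4a,5,8,8a-hexahydronaphthalene-4-carboxylate (C5 epimers; carboxylate at C4) | CCCCCCCCCCCCCCCCC1=C[C@@H](C(=O)[O-])[C@H]2C(O)C(C(=O)OC)=C(CCCCCCCCCCCCCCCC)C[C@H]2[C@@H]1C(=O)OC.[Li+] | intermediate
18 | trimethyl (1S,4R,4aS,8aR)-2,7-dihexadecyl-5-hydroxy-1,4,4a,5,8,8a-hexahydronaphthalene-1,4,6-tricarboxylate (C5 epimers) | CCCCCCCCCCCCCCCCC1=C[C@@H](C(=O)OC)[C@H]2C(O)C(C(=O)OC)=C(CCCCCCCCCCCCCCCC)C[C@H]2[C@@H]1C(=O)OC | intermediate
19 | trimethyl (1S,4R,4aS,8aR)-2,7-dihexadecyl-5-oxo-1,4,4a,5,8,8a-hexahydronaphthalene-1,4,6-tricarboxylate | CCCCCCCCCCCCCCCCC1=C[C@@H](C(=O)OC)[C@H]2C(=O)C(C(=O)OC)=C(CCCCCCCCCCCCCCCC)C[C@H]2[C@@H]1C(=O)OC | target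

**Step count and risks**

Total step count: 10. Longest linear sequence: 8 steps (steps 1, 2, 3, 6, 7, 8, 9, 10).

Steps most likely to fail:

Step 7. The conformational penalty of the ester tether and the unactivated alkene may make the concerted cycloaddition slower than oligomerisation of the diene or dehydrogenation of ring A. The fallback sets out from 14 and comes back at 16. The thermal pericyclic reaction is replaced by a stepwise, triplet-sensitised cycloaddition and an anionic ring expansion. Irradiation (405 nm) with thioxanthone in MeCN should close the lactone first (C4a–C5, five-membered ring), and the 1,4-diradical should collapse at C6 to the cis-fused vinylcyclobutane lactone F1, which has a C6–C8a bond and an octadec-1-en-2-yl group on C6; any collapse at C8 gives 15 directly. DBU in toluene should then open the strained cyclobutane by retro-Michael reaction (the C1 ester enolate expels the C6 dienolate), and the dienolate should reclose through C8 onto C8a (vinylogous Michael addition), giving 16 after thermodynamic protonation at C1.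

Step 3. The lipase may discriminate poorly between the two vinylic arms at the α-carbon (low enantioselectivity), or turn over the lipophilic substrate slowly. The fallback sets out from 4 and comes back at 6. Chemical differentiation and classical resolution are used instead of the enzyme. One equivalent of LiOH (THF–MeOH–H2O, 0 °C) should hydrolyse only the ester that is not flanked by the hexadecyl group, giving 3-hexadecyl-4-(methoxycarbonyl)benzoic acid F2. Birch reduction of its lithium salt (Li, NH3–THF, −78 °C; NH4Cl) should give the racemic dihydro acid F3. Crystallisation with the appropriate 1-phenylethylamine enantiomer (chosen by trial) should give the diastereomerically pure ammonium salt F4 of the (1S) acid, and dilute KHSO4 then liberates 6.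

Step 6. The ambident enolate may be acylated on carbon, or the acid chloride 13 may lose configuration at its doubly allylic α-carbon through ketene formation. The fallback sets out from 11 and 6 and comes back at 14. Nucleophilic vinylic substitution by the carboxylate is used instead of O-acylation by an activated acid. 11 is formylated as before and the enolate is treated with (COCl)2 and catalytic DMF to give methyl (2Z)-2-(chloromethylidene)-3-methylidenenonadecanoate F5. 6 is converted with Cs2CO3 in MeOH into caesium (1S)-3-hexadecyl-4-(methoxycarbonyl)cyclohexa-2,5-diene-1-carboxylate F6. The carboxylate, whose α-carbon is not acidic, should displace chloride by addition–elimination (DMF, rt) with retention of the double-bond geometry, giving 14.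

Further compounds
F1 | step 7 | vinylcyclobutane lactone: C4 carboxyl lactonised onto O–C5, cyclobutane C4a–C5–C6–C8a cis-fused to ring A, C6 bearing CO2Me and octadec-1-en-2-yl, C1 bearing CO2Me (C1, C5, C6 unassigned) | CCCCCCCCCCCCCCCCC1=C[C@@H](C(=O)O3)[C@H]2C3C(C(=O)OC)(C(=C)CCCCCCCCCCCCCCCC)[C@H]2C1C(=O)OC
F2 | step 3 | 3-hexadecyl-4-(methoxycarbonyl)benzoic acid | CCCCCCCCCCCCCCCCc1cc(C(=O)O)ccc1C(=O)OC
F3 | step 3 | 3-hexadecyl-4-(methoxycarbonyl)cyclohexa-2,5-diene-1-carboxylic acid (racemic, cis and trans) | CCCCCCCCCCCCCCCCC1=CC(C(=O)O)C=CC1C(=O)OC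
F4 | step 3 | 1-phenylethylammonium (1S)-3-hexadecyl-4-(methoxycarbonyl)cyclohexa-2,5-diene-1-carboxylate (configuration of the amine not encoded in the SMILES) | CCCCCCCCCCCCCCCCC1=C[C@@H](C(=O)[O-])C=CC1C(=O)OC.CC([NH3+])c1ccccc1
F5 | step 6 | methyl (2Z)-2-(chloromethylidene)-3-methylidenenonadecanoate | Cl/C=C(\C(=O)OC)C(=C)CCCCCCCCCCCCCCCC
F6 | step 6 | caesium (1S)-3-hexadecyl-4-(methoxycarbonyl)cyclohexa-2,5-diene-1-carboxylate | CCCCCCCCCCCCCCCCC1=C[C@@H](C(=O)[O-])C=CC1C(=O)OC.[Cs+]
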